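**Strategy**

Everything rests on the C3–C3a bond. In the target, C3 of the dihydrofuran ring carries ring A (through C3a) and the one-carbon arm C9 beside the O1–C2(aryl) unit; moving C3a back from C3 to C9 reveals a 2-arylchroman-4-one with C9 as carbonyl carbon. The key step exploits this relationship: trivalent iodine in trimethyl orthoformate drives the ring A ipso carbon of an enantiopure (2S)-flavanone from the carbonyl carbon to C3, which in one operation contracts the pyranone to the dihydrofuran, forms C3–C3a, sets C3 trans to the C2 aryl group and delivers C9 as a methyl ester. The precursor is a (2S)-flavanone whose phenol and side-chain alcohol are masked as acetates.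

Key step: step 7

Remark: ring A is the benzo ring, ring B the 2-aryl ring, ring C the oxygen heterocycle and C9 the exocyclic carbon on C3; the three starting materials and both enantiomers of the ligand t-BuPyOx are taken as purchasable; the ligand enantiomer in step 6 is chosen by analogy with the facial sense known for cyclic enones and should be confirmed on the first batch, the other enantiomer being used if the sense proves opposite.

**Route**

Step 1
Reactants: 1 1-(2-hydroxy-3-methoxyphenyl)ethanone (2'-hydroxy-3'-methoxyacetophenone)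
Product: 2 1-(5-bromo-2-hydroxy-3-methoxyphenyl)ethanone
Conditions: NBS, MeCN, 0 °C to rt
Reagents that add atoms: N-bromosuccinimide, O=C1CCC(=O)N1Br
Why: Electrophilic aromatic bromination should go para to the free hydroxyl group, the most activated position and the one meta to the deactivating acetyl group (the same sense as in the bromination of o-vanillin), while ionic conditions at low temperature leave the methyl ketone alone.

Step 2
Reactants: 2 1-(5-bromo-2-hydroxy-3-methoxyphenyl)ethanone
Product: 4 6-bromo-8-methoxy-4H-chromen-4-one, via enaminone 3 (not isolated)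
Conditions: Me2NCH(OMe)2, toluene, 100 °C; then conc. HCl, CH2Cl2, 40 °C
Reagents that add atoms: N,N-dimethylformamide dimethyl acetal, COC(OC)N(C)C
Why: Condensation of the methyl ketone with the amide acetal gives the vinylogous amide, and acid-promoted addition of the phenol with loss of dimethylamine closes the pyranone (enaminone route to chromones).

Step 3
Reactants: 4 6-bromo-8-methoxy-4H-chromen-4-one; 5 allyl acetate
Product: 7 3-(8-methoxy-4-oxo-4H-chromen-6-yl)propyl acetate, via alkylborane 6 (not isolated)
Conditions: 5 (slight excess), 9-BBN, THF, 0 °C to rt; then 4, Pd(dppf)Cl2, Cs2CO3, DMF/H2O, rt to 50 °C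
Reagents that add atoms: none
Why: Anti-Markovnikov hydroboration puts boron on the chain terminus, and B-alkyl Suzuki–Miyaura coupling of alkylborane 6 with the aryl bromide (oxidative addition to zerovalent palladium, base-assisted transmetalation, reductive elimination favoured by dppf over β-hydride elimination) should attach the three-carbon chain at C6, the mild carbonate base sparing pyranone and acetate.

Step 4
Reactants: 8 2,6-dimethoxy-4-(4,4,5,5-tetramethyl-1,3,2-dioxaborolan-2-yl)phenol
Product: 9 2,6-dimethoxy-4-(4,4,5,5-tetramethyl-1,3,2-dioxaborolan-2-yl)phenyl acetate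
Conditions: Ac2O, pyridine, DMAP (cat.), CH2Cl2, rt
Reagents that add atoms: acetic anhydride, CC(=O)OC(C)=O
Why: DMAP-catalysed O-acylation of the hindered phenol should be clean, and the acetate is needed before the periodate step, which would otherwise oxidise the free 2,6-dimethoxyphenol.

Step 5
Reactants: 9 2,6-dimethoxy-4-(4,4,5,5-tetramethyl-1,3,2-dioxaborolan-2-yl)phenyl acetate
Product: 10 (4-acetoxy-3,5-dimethoxyphenyl)boronic acid
Conditions: NaIO4, NH4OAc, acetone/H2O, rt
Reagents that add atoms: water, O
Why: Periodate cleaves the pinacol released in the hydrolysis equilibrium (glycol cleavage), which should drive the boronate to the free boronic acid under near-neutral conditions that leave the aryl acetate intact.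

Step 6
Reactants: 7 3-(8-methoxy-4-oxo-4H-chromen-6-yl)propyl acetate; 10 (4-acetoxy-3,5-dimethoxyphenyl)boronic acid
Product: 11 3-[(2S)-2-(4-acetoxy-3,5-dimethoxyphenyl)-8-methoxy-4-oxo-3,4-dihydro-2H-chromen-6-yl]propyl acetate, the (2S)-flavanone
Conditions: Pd(OCOCF3)2 (5 mol%), (R)-t-BuPyOx (6 mol%), NH4PF6 (30 mol%), H2O (5 equiv), ClCH2CH2Cl, 60 °C
Reagents that add atoms: none
Why: Asymmetric conjugate addition of an arylboronic acid to a chromone under cationic divalent palladium/pyridine–oxazoline catalysis (aryl transfer from boron, enantio-determining carbopalladation of C2=C3, protonolysis of the palladium enolate by water) should give the flavanone, the tert-butyl group of the ligand differentiating the enone faces so that the (R)-ligand is expected to set C2 as (S).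

Step 7
Reactants: 11 3-[(2S)-2-(4-acetoxy-3,5-dimethoxyphenyl)-8-methoxy-4-oxo-3,4-dihydro-2H-chromen-6-yl]propyl acetate
Product: 15 methyl (2S,3S)-2-(4-acetoxy-3,5-dimethoxyphenyl)-5-(3-acetoxypropyl)-7-methoxy-2,3-dihydro-1-benzofuran-3-carboxylate (2,3-trans), via enol ether 12 (not isolated), via iodane 13 (not isolated), via orthoester 14 (not isolated)
Conditions: PhI(OAc)2 (1.2 equiv), conc. H2SO4, HC(OMe)3, rt; then H2O, NaHCO3 work-up
Reagents that add atoms: trimethyl orthoformate, COC(OC)OC; water, O
Why: Acid-catalysed exchange with the orthoformate turns the C4 ketone into methyl enol ether 12, the trivalent iodine electrophile adds to C3 on the face opposite the equatorial C2 aryl group and methanol caps C4, giving the 2,3-trans iodane ketal 13 whose equatorial C3–I bond is antiperiplanar to the ring bond C4–C4a. The ipso carbon C4a, activated by the ortho oxygen O1, then shifts from C4 to C3 as iodobenzene leaves, which is the oxidative 1,2-aryl rearrangement of aryl ketones by trivalent iodine (or trivalent thallium) in trimethyl orthoformate in its known form as the ring contraction of flavanones. The dihydrofuran ring is therefore closed by contraction and not by cyclisation: C3–C3a forms through a bridged phenonium-type transition state (formally 3-exo-tet at C3) while C4–C4a breaks, and the resulting dimethoxycarbenium ion at C9 is trapped by methanol as orthoester 14, which aqueous work-up hydrolyses to the methyl ester. The new C3 stereocentre is under substrate control from C2, since anti iodination followed by migration with inversion at C3 places the ester where the iodine stood, trans to the aryl group, which is also the more stable epimer. The step needs ring A migration to win over ring B migration (isoflavone) and over elimination to the flavone, and it needs C2 to keep its configuration; the antiperiplanar C4–C4a bond, the donor O1 on ring A and the 4-acetoxy group, which makes ring B a poor migrating group and disfavours ionisation or retro-oxa-Michael opening at C2–O1, should secure both.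

Step 8
Reactants: 15 methyl (2S,3S)-2-(4-acetoxy-3,5-dimethoxyphenyl)-5-(3-acetoxypropyl)-7-methoxy-2,3-dihydro-1-benzofuran-3-carboxylate
Product: 16 4-[(2S,3R)-3-(hydroxymethyl)-5-(3-hydroxypropyl)-7-methoxy-2,3-dihydro-1-benzofuran-2-yl]-2,6-dimethoxyphenol (target)
Conditions: LiAlH4, THF, 0 °C; aq. Rochelle salt work-up
Reagents that add atoms: none
Why: Hydride reduction should convert the C9 methyl ester into the hydroxymethyl group and cleave the alkyl and the aryl acetate in the same operation without touching C2 or C3 (the descriptor at C3 changes from S to R only because CH2OH ranks below C2).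

**Compound list**

1 | 1-(2-hydroxy-3-methoxyphenyl)ethanone | CC(=O)c1cccc(OC)c1O | starting material
2 | 1-(5-bromo-2-hydroxy-3-methoxyphenyl)ethanone | CC(=O)c1cc(Br)cc(OC)c1O | intermediate
3 | (E)-1-(5-bromo-2-hydroxy-3-methoxyphenyl)-3-(dimethylamino)prop-2-en-1-one (enaminone; not isolated) | CN(C)/C=C/C(=O)c1cc(Br)cc(OC)c1O | intermediate
4 | 6-bromo-8-methoxy-4H-chromen-4-one | COc1cc(Br)cc2c(=O)ccoc12 | intermediate
5 | allyl acetate (prop-2-en-1-yl acetate) | CC(=O)OCC=C | starting material
6 | 3-(9-borabicyclo[3.3.1]nonan-9-yl)propyl acetate (alkylborane; not isolated) | CC(=O)OCCCB1C2CCCC1CCC2 | intermediate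
7 | 3-(8-methoxy-4-oxo-4H-chromen-6-yl)propyl acetate | COc1cc(CCCOC(C)=O)cc2c(=O)ccoc12 | intermediate
8 | 2,6-dimethoxy-4-(4,4,5,5-tetramethyl-1,3,2-dioxaborolan-2-yl)phenol | COc1cc(B2OC(C)(C)C(C)(C)O2)cc(OC)c1O | starting material
9 | 2,6-dimethoxy-4-(4,4,5,5-tetramethyl-1,3,2-dioxaborolan-2-yl)phenyl acetate | COc1cc(B2OC(C)(C)C(C)(C)O2)cc(OC)c1OC(C)=O | intermediate
10 | (4-acetoxy-3,5-dimethoxyphenyl)boronic acid | COc1cc(B(O)O)cc(OC)c1OC(C)=O | intermediate
11 | 3-[(2S)-2-(4-acetoxy-3,5-dimethoxyphenyl)-8-methoxy-4-oxo-3,4-dihydro-2H-chromen-6-yl]propyl acetate | COc1cc([C@@H]2CC(=O)c3cc(CCCOC(C)=O)cc(OC)c3O2)cc(OC)c1OC(C)=O | intermediate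
12 | 3-[(2S)-2-(4-acetoxy-3,5-dimethoxyphenyl)-4,8-dimethoxy-2H-chromen-6-yl]propyl acetate (enol ether; not isolated) | COc1cc([C@@H]2C=C(OC)c3cc(CCCOC(C)=O)cc(OC)c3O2)cc(OC)c1OC(C)=O | intermediate
13 | 3-[(2R,3R)-2-(4-acetoxy-3,5-dimethoxyphenyl)-3-[acetoxy(phenyl)iodanyl]-4,4,8-trimethoxy-3,4-dihydro-2H-chromen-6-yl]propyl acetate (2,3-trans iodane ketal; not isolated) | COc1cc([C@@H]2[C@@H](I(OC(C)=O)c4ccccc4)C(OC)(OC)c3cc(CCCOC(C)=O)cc(OC)c3O2)cc(OC)c1OC(C)=O | intermediate
14 | 3-[(2S,3S)-2-(4-acetoxy-3,5-dimethoxyphenyl)-7-methoxy-3-(trimethoxymethyl)-2,3-dihydro-1-benzofuran-5-yl]propyl acetate (orthoester; not isolated) | COc1cc([C@H]2Oc3c(OC)cc(CCCOC(C)=O)cc3[C@@H]2C(OC)(OC)OC)cc(OC)c1OC(C)=O | intermediate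
15 | methyl (2S,3S)-2-(4-acetoxy-3,5-dimethoxyphenyl)-5-(3-acetoxypropyl)-7-methoxy-2,3-dihydro-1-benzofuran-3-carboxylate | COc1cc([C@H]2Oc3c(OC)cc(CCCOC(C)=O)cc3[C@@H]2C(=O)OC)cc(OC)c1OC(C)=O | intermediate
16 | 4-[(2S,3R)-3-(hydroxymethyl)-5-(3-hydroxypropyl)-7-methoxy-2,3-dihydro-1-benzofuran-2-yl]-2,6-dimethoxyphenol | COc1cc([C@H]2Oc3c(OC)cc(CCCO)cc3[C@@H]2CO)cc(OC)c1O | target

**Step count**

Total: 8 steps. Longest linear sequence: 6 steps (1, 2, 3, 6, 7, 8); the boronic acid branch (4, 5) joins at step 6.

**Steps most likely to fail**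

Step 7. What may go wrong:
- the C3 iodane may lose the C2 proton (flavone) or let ring B shift instead of ring A (isoflavone);
- the acidic medium may strip the aryl acetate, so that the oxidant attacks the free phenol;
- reversible opening of the C2–O1 bond may erode the configuration at C2.

Step 6. What may go wrong: poor facial selectivity on this 8-methoxychromone, or erosion of the enantiomeric purity by reversible ring opening under the reaction conditions.

The fallback sets out from 7 and 10 and returns at 11. It gives up catalytic asymmetric induction in favour of resolution. Conjugate addition with Pd(OCOCF3)2 and achiral 2,2'-bipyridine under otherwise similar conditions should give the racemic flavanone, 3-[2-(4-acetoxy-3,5-dimethoxyphenyl)-8-methoxy-4-oxo-3,4-dihydro-2H-chromen-6-yl]propyl acetate F1. Preparative chromatography on a polysaccharide chiral stationary phase should then deliver 11, while the (2R)-flavanone, 3-[(2R)-2-(4-acetoxy-3,5-dimethoxyphenyl)-8-methoxy-4-oxo-3,4-dihydro-2H-chromen-6-yl]propyl acetate F2, is set aside.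

Step 3. What may go wrong: opening of the pyranone ring or hydrolysis of the acetate by the aqueous base of the coupling, or protodebromination in place of alkyl transfer.

The fallback sets out from 2 (with alkylborane 6 made as before) and returns at 7. It moves the carbon–carbon coupling ahead of ring formation, so that the heterocycle never meets base. Coupling of 2 with 6 (Pd(OAc)2, SPhos, K3PO4, THF/H2O) should give the acetophenone, 3-(3-acetyl-4-hydroxy-5-methoxyphenyl)propyl acetate F3. Condensation with N,N-dimethylformamide dimethyl acetal should give the enaminone, 3-[3-[(E)-3-(dimethylamino)prop-2-enoyl]-4-hydroxy-5-methoxyphenyl]propyl acetate F4, which conc. HCl in CH2Cl2 should close to 7.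

Further compounds
F1 | step 6 | racemic 3-[2-(4-acetoxy-3,5-dimethoxyphenyl)-8-methoxy-4-oxo-3,4-dihydro-2H-chromen-6-yl]propyl acetate | COc1cc(C2CC(=O)c3cc(CCCOC(C)=O)cc(OC)c3O2)cc(OC)c1OC(C)=O
F2 | step 6 | 3-[(2R)-2-(4-acetoxy-3,5-dimethoxyphenyl)-8-methoxy-4-oxo-3,4-dihydro-2H-chromen-6-yl]propyl acetate | COc1cc([C@H]2CC(=O)c3cc(CCCOC(C)=O)cc(OC)c3O2)cc(OC)c1OC(C)=O
F3 | step 3 | 3-(3-acetyl-4-hydroxy-5-methoxyphenyl)propyl acetate | CC(=O)OCCCc1cc(OC)c(O)c(C(C)=O)c1
F4 | step 3 | 3-[3-[(E)-3-(dimethylamino)prop-2-enoyl]-4-hydroxy-5-methoxyphenyl]propyl acetate | CN(C)/C=C/C(=O)c1cc(CCCOC(C)=O)cc(OC)c1O
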